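**Retrosynthetic overview**
1. Target 16 comes from O-acylation of the C7 hydroxyl of 14 with octanoyl chloride 15; 14 comes from 13 by dehydrogenation across C4a/C5.
2. 13 comes from 11: acid unmasks the C1 aldehyde and the C3 ketone (a 1,5-dicarbonyl pair) and cyclodehydration closes the pyran (ring B, formed second).
3. 11 comes from 9 + 7 by a [4+2] Michael–benzoin annulation that joins aldehyde 9 (C8, C8a, C1) and ene-1,2-dione 7 (C4a, C5, C6, C7 with the C4/C3 arm) through C4a–C8a and C7–C8; the carbocycle (ring A, formed first) and the C7 stereocentre arise here.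
4. Enabling feature: in ring A the tertiary α-ketol C8(=O)–C7(OH)CH3 (acyloin retron) overlaps the 1,5-dicarbonyl C8(=O)–C8a–C4a–C5–C6(=O) (Michael retron), so C6/C7 can enter as a 1,2-dione and C8 as an aldehyde.
5. 7 comes from a Wittig reaction of aldehyde 3 (from ethyl 3-oxodecanoate 1) with dione ylide 6 (from 4); 9 comes from oxidation of 3,3-diethoxypropan-1-ol 8.

Key step: step 6

Remark (assumption): isochromene locants (C1, O2, C3, C4, C4a, C5–C8, C8a) are used for all intermediates; C4a and C8a of 10–13 are transient stereocentres that become sp2 on the way to 14, so they are left undefined in names and SMILES and only C7 is tracked.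
Remark (assumption): the sense of induction at C7 by the carbene catalyst named in step 6 is assigned by analogy; should a trial run give 7S, the enantiomeric carbene is used. The prolinol ether enantiomer to pair with the carbene is chosen by trial.

Step 1
Reactants: 1 ethyl 3-oxodecanoate
Product: 2 ethyl 2-(2-heptyl-1,3-dioxolan-2-yl)acetate
Conditions: ethylene glycol, p-TsOH (cat.), toluene, reflux, Dean–Stark trap
Reagents that add atoms: ethylene glycol, OCCO
Why: acid-catalysed ketalisation of the ketone of a β-keto ester with azeotropic removal of water masks the later C3 carbonyl and leaves the ester free for reduction.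

Step 2
Reactants: 2 ethyl 2-(2-heptyl-1,3-dioxolan-2-yl)acetate
Product: 3 2-(2-heptyl-1,3-dioxolan-2-yl)acetaldehyde
Conditions: iBu2AlH (1.05 equiv), CH2Cl2, −78 °C; aq. potassium sodium tartrate
Reagents that add atoms: none
Why: low-temperature half-reduction of an ester by iBu2AlH should stop at the aldehyde because the tetrahedral aluminium hemiacetal, chelated by the β-dioxolane oxygen, survives until work-up.

Step 3
Reactants: 4 1-bromobutane-2,3-dione
Product: 6 1-(triphenyl-λ5-phosphanylidene)butane-2,3-dione, via phosphonium bromide 5 (not isolated)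
Conditions: PPh3, toluene, 23 °C; then aq. Na2CO3, CH2Cl2
Reagents that add atoms: triphenylphosphine, c1ccc(cc1)P(c1ccccc1)c1ccccc1
Why: SN2 alkylation of the phosphine by the α-bromo ketone and deprotonation of the acidic salt give the acyl-stabilised ylide (Wittig reagent formation), as with bromopyruvate-derived ylides.

Step 4
Reactants: 3 2-(2-heptyl-1,3-dioxolan-2-yl)acetaldehyde; 6 1-(triphenyl-λ5-phosphanylidene)butane-2,3-dione
Product: 7 (4E)-6-(2-heptyl-1,3-dioxolan-2-yl)hex-4-ene-2,3-dione
Conditions: CH2Cl2, 40 °C
Reagents that add atoms: none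
Why: Wittig olefination with a carbonyl-stabilised ylide should give the E-enone selectively under neutral conditions that the dioxolane tolerates.

Step 5
Reactants: 8 3,3-diethoxypropan-1-ol
Product: 9 3,3-diethoxypropanal
Conditions: Dess–Martin periodinane, pyridine, CH2Cl2, 0 °C; used crude
Reagents that add atoms: none
Why: Dess–Martin oxidation of the primary alcohol under pyridine buffering should give the β-acetal aldehyde without acid-induced loss of ethanol.

Step 6
Reactants: 7 (4E)-6-(2-heptyl-1,3-dioxolan-2-yl)hex-4-ene-2,3-dione; 9 3,3-diethoxypropanal (1.5 equiv)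
Product: 11 (2R)-4-(diethoxymethyl)-5-[(2-heptyl-1,3-dioxolan-2-yl)methyl]-2-hydroxy-2-methylcyclohexane-1,3-dione, via keto aldehyde 10 (not isolated)
Conditions: α,α-diphenylprolinol trimethylsilyl ether (20 mol%, the enantiomer that leads with the carbene to (2R)-11), (5aR,10bS)-aminoindanol-derived N-C6F5 triazolium tetrafluoroborate (10 mol%), NaOAc (20 mol%), CHCl3, 23 °C
Reagents that add atoms: none
Why: Proposed new method: the secondary amine converts aldehyde 9 into its enamine, which adds by an inverse-electron-demand oxa-Diels–Alder/Michael pathway to the β-carbon of ene-1,2-dione 7 (C8a–C4a bond) and releases keto aldehyde 10; the triazolylidene carbene then turns the aldehyde into a Breslow intermediate whose acyl-anion carbon C8 attacks the methyl ketone C7 (C7–C8 bond) in a 6-exo-trig crossed aldehyde–ketone benzoin closure of the carbocycle. The closest known reaction type is the enamine/carbene Michael–benzoin cascade of aldehydes with alkylidene 1,3-dicarbonyl compounds to α-hydroxycyclopentanones, together with amine-catalysed hetero-Diels–Alder additions of aldehydes to β,γ-unsaturated α-keto esters and carbene-catalysed six-ring aldehyde–ketone benzoin cyclisations; new is the ene-1,2-dione acceptor, whose distal carbonyl is attacked so that a six-membered ring results. C4a (and the epimerisable C8a) are set by the prolinol catalyst and are erased later, while C7 is set by the chiral carbene on this C4a-defined substrate, so any 7-epimer is a diastereomer that chromatography can remove. The step needs chemoselectivity (enamine addition must outrun carbene-mediated Stetter and cross-benzoin reactions of 7, which the high heterodiene reactivity of the ene-dione towards enamines should secure) and regioselectivity for C7 over C6 (C7 is the less hindered methyl ketone, whereas C6 is tied up as the enol/lactol oxygen right after the Michael step and its attack would give a more strained five-membered acyloin).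

Step 7
Reactants: 11 (2R)-4-(diethoxymethyl)-5-[(2-heptyl-1,3-dioxolan-2-yl)methyl]-2-hydroxy-2-methylcyclohexane-1,3-dione
Product: 13 (7R)-3-heptyl-7-hydroxy-7-methyl-4a,5-dihydro-6H-isochromene-6,8(7H)-dione (C4a epimers), via triketo aldehyde 12 (not isolated)
Conditions: CF3CO2H, H2O, CH2Cl2, 0 to 23 °C
Reagents that add atoms: water, O
Why: aqueous acid hydrolyses the diethyl acetal and the dioxolane to the 1,5-dicarbonyl pair C1 aldehyde/C3 ketone, and the enolised β-keto aldehyde oxygen closes onto the C3 ketone (6-exo-trig) with loss of water to the 4H-pyran (1,5-dicarbonyl cyclodehydration); C1 rather than C8 should supply the ring oxygen because the formyl group is the more enolised carbonyl and C8 is flanked by the quaternary C7, which is untouched.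

Step 8
Reactants: 13 (7R)-3-heptyl-7-hydroxy-7-methyl-4a,5-dihydro-6H-isochromene-6,8(7H)-dione
Product: 14 (7R)-3-heptyl-7-hydroxy-7-methyl-6H-isochromene-6,8(7H)-dione
Conditions: DDQ (1.1 equiv), CH2Cl2, 0 to 23 °C
Reagents that add atoms: none
Why: DDQ should abstract the doubly allylic hydride at C4a of the 4H-pyran to a 2-benzopyrylium ion that loses the acidic C5 proton (4H-pyran to pyrylium/anhydrobase dehydrogenation); the last transient stereocentre vanishes and the quaternary C7 cannot epimerise.

Step 9
Reactants: 14 (7R)-3-heptyl-7-hydroxy-7-methyl-6H-isochromene-6,8(7H)-dione; 15 octanoyl chloride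
Product: 16 (7R)-3-heptyl-7-methyl-6,8-dioxo-7,8-dihydro-6H-isochromen-7-yl octanoate
Conditions: Et3N, DMAP (cat.), CH2Cl2, 0 to 23 °C
Reagents that add atoms: none
Why: DMAP-catalysed acyl transfer to the tertiary α-ketol gives the ester; no bond to C7 is broken, so the configuration is retained.

**Compound list**
1 | ethyl 3-oxodecanoate | CCCCCCCC(=O)CC(=O)OCC | starting material
2 | ethyl 2-(2-heptyl-1,3-dioxolan-2-yl)acetate | CCCCCCCC1(CC(=O)OCC)OCCO1 | intermediate
3 | 2-(2-heptyl-1,3-dioxolan-2-yl)acetaldehyde | CCCCCCCC1(CC=O)OCCO1 | intermediate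
4 | 1-bromobutane-2,3-dione | CC(=O)C(=O)CBr | starting material
5 | (2,3-dioxobutyl)triphenylphosphonium bromide | CC(=O)C(=O)C[P+](c1ccccc1)(c1ccccc1)c1ccccc1.[Br-] | intermediate
6 | 1-(triphenyl-λ5-phosphanylidene)butane-2,3-dione | CC(=O)C(=O)C=P(c1ccccc1)(c1ccccc1)c1ccccc1 | intermediate
7 | (4E)-6-(2-heptyl-1,3-dioxolan-2-yl)hex-4-ene-2,3-dione | CC(=O)C(=O)/C=C/CC1(CCCCCCC)OCCO1 | intermediate
8 | 3,3-diethoxypropan-1-ol | CCOC(CCO)OCC | starting material
9 | 3,3-diethoxypropanal | CCOC(CC=O)OCC | intermediate
10 | 2-(diethoxymethyl)-3-[(2-heptyl-1,3-dioxolan-2-yl)methyl]-5,6-dioxoheptanal (open form, in equilibrium with its lactol) | CCOC(OCC)C(C=O)C(CC1(CCCCCCC)OCCO1)CC(=O)C(C)=O | intermediate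
11 | (2R)-4-(diethoxymethyl)-5-[(2-heptyl-1,3-dioxolan-2-yl)methyl]-2-hydroxy-2-methylcyclohexane-1,3-dione | O[C@]1(C)C(=O)CC(CC2(CCCCCCC)OCCO2)C(C(OCC)OCC)C1=O | intermediate
12 | (3R)-3-hydroxy-3-methyl-2,4-dioxo-6-(2-oxononyl)cyclohexane-1-carbaldehyde | O[C@]1(C)C(=O)CC(CC(=O)CCCCCCC)C(C=O)C1=O | intermediate
13 | (7R)-3-heptyl-7-hydroxy-7-methyl-4a,5-dihydro-6H-isochromene-6,8(7H)-dione | O[C@]1(C)C(=O)CC2C=C(CCCCCCC)OC=C2C1=O | intermediate
14 | (7R)-3-heptyl-7-hydroxy-7-methyl-6H-isochromene-6,8(7H)-dione | O[C@]1(C)C(=O)C=C2C=C(CCCCCCC)OC=C2C1=O | intermediate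
15 | octanoyl chloride | CCCCCCCC(Cl)=O | starting material
16 | (7R)-3-heptyl-7-methyl-6,8-dioxo-7,8-dihydro-6H-isochromen-7-yl octanoate | CCCCCCCC(=O)O[C@]1(C)C(=O)C=C2C=C(CCCCCCC)OC=C2C1=O | target

**Step count**
Total: 9 steps. Longest linear sequence: 7 steps (1, 2, 4, 6, 7, 8, 9).

**Steps most likely to fail**

Step 6 (proposed new method). What may go wrong: the two catalytic cycles interfere. The carbene may add aldehyde 9 to 7 in a Stetter or intermolecular cross-benzoin sense before the enamine addition, the enamine of 9 may lose ethoxide, or ring closure may occur at C6 to the five-membered acyloin. Fallback with known chemistry, setting out from 7 (with 9) and returning at 11: the two events are run separately. An amine-catalysed inverse-electron-demand hetero-Diels–Alder reaction of 9 with 7 (α,α-diphenylprolinol trimethylsilyl ether of the required handedness, CH2Cl2, then wet silica gel) should give the isolable lactol 1-[5-(diethoxymethyl)-4-[(2-heptyl-1,3-dioxolan-2-yl)methyl]-6-hydroxy-5,6-dihydro-4H-pyran-2-yl]ethan-1-one F1. F1 alone is then treated with the chiral triazolium salt and Et3N in toluene; through its open form it should undergo the intramolecular crossed aldehyde–ketone benzoin reaction to 11, with the carbene enantiomer screened on a substrate of defined C4a configuration.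

Step 8. What may go wrong: over-oxidation or decomposition of the electron-rich, air- and acid-sensitive 4H-pyran 13 during hydride abstraction. Fallback setting out from 11 and returning at 14: the C4a=C5 unsaturation is introduced before the pyran exists. Dehydrogenation of the C6 ketone of 11 with IBX (DMSO, 65 °C) should give (2R)-6-(diethoxymethyl)-5-[(2-heptyl-1,3-dioxolan-2-yl)methyl]-2-hydroxy-2-methylcyclohex-4-ene-1,3-dione F2. The acid treatment of step 7 (CF3CO2H, H2O, CH2Cl2) then unmasks C1 and C3 and should cyclodehydrate F2 directly to 14.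

Step 4. What may go wrong: sluggish olefination by the doubly acyl-stabilised ylide together with its self-condensation through the free acetyl carbonyl. Fallback setting out from 3 and returning at 7: Horner–Wadsworth–Emmons olefination of 3 with the lactate-derived dimethyl [3-(tert-butyldimethylsilyloxy)-2-oxobutyl]phosphonate (COP(=O)(CC(=O)C(C)O[Si](C)(C)C(C)(C)C)OC; LiCl, iPr2NEt, MeCN) should give (4E)-2-[(tert-butyldimethylsilyl)oxy]-6-(2-heptyl-1,3-dioxolan-2-yl)hex-4-en-3-one F3. Desilylation with HF·pyridine/pyridine in THF should give (4E)-6-(2-heptyl-1,3-dioxolan-2-yl)-2-hydroxyhex-4-en-3-one F4, and Dess–Martin oxidation of this α-hydroxy ketone gives 7.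

**Further compounds**
F1 | step 6 | 1-[5-(diethoxymethyl)-4-[(2-heptyl-1,3-dioxolan-2-yl)methyl]-6-hydroxy-5,6-dihydro-4H-pyran-2-yl]ethan-1-one | CCOC(OCC)C1C(O)OC(C(C)=O)=CC1CC1(CCCCCCC)OCCO1
F2 | step 8 | (2R)-6-(diethoxymethyl)-5-[(2-heptyl-1,3-dioxolan-2-yl)methyl]-2-hydroxy-2-methylcyclohex-4-ene-1,3-dione | O[C@]1(C)C(=O)C=C(CC2(CCCCCCC)OCCO2)C(C(OCC)OCC)C1=O
F3 | step 4 | (4E)-2-[(tert-butyldimethylsilyl)oxy]-6-(2-heptyl-1,3-dioxolan-2-yl)hex-4-en-3-one | CC(O[Si](C)(C)C(C)(C)C)C(=O)/C=C/CC1(CCCCCCC)OCCO1
F4 | step 4 | (4E)-6-(2-heptyl-1,3-dioxolan-2-yl)-2-hydroxyhex-4-en-3-one | CC(O)C(=O)/C=C/CC1(CCCCCCC)OCCO1
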